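## Retrosynthetic overview

1. Key C–C disconnection: each cinnamoyl Cα=Cβ bond goes back to 4-hydroxybenzaldehyde (1) and malonic acid (2), joined by an aldol-type Knoevenagel–Doebner condensation through the arylidenemalonic acid (3) to (E)-p-coumaric acid (4).
2. Acid 4 is masked and activated: O-acetate (5), then acid chloride (6).
3. Spermidine (7) is differentiated at nitrogen: primary amines as trifluoroacetamides (8, in situ), N4 as Boc (9), then release of the primary amines gives N4-Boc-spermidine (10).
4. Two amide C–N disconnections: 10 + 2 × 6 gives bisamide 11; O-deacetylation (12), Boc removal (hydrochloride 13) and free-basing give the target (14).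
5. No ring is formed; both benzene rings come intact from 1, and the only stereo-elements are the two E double bonds set in the condensation.

Assumption: the target has no stereocentre, so "single enantiomer" is read as the single (E,E) geometric isomer drawn. All cinnamoyl compounds are handled in amber glassware to avoid E/Z photoisomerisation.

## Route

Step 1
Reactants: 1 4-hydroxybenzaldehyde; 2 malonic acid
Product: 4 (E)-4-hydroxycinnamic acid (p-coumaric acid), via 4-hydroxybenzylidenemalonic acid 3 (not isolated)
Conditions: 2 (2.0 equiv), piperidine (0.1 equiv), pyridine, 70 → 90 °C, 4 h; then ice/aq HCl, filter, recrystallise from H2O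
Reagents that add atoms: none
Why: Knoevenagel–Doebner condensation (amine-catalysed aldol-type addition of malonic acid to the aldehyde, dehydration, then pyridine-promoted decarboxylation) forms the Cα–Cβ bond and gives the thermodynamically favoured E-alkene.

Step 2
Reactants: 4 (E)-4-hydroxycinnamic acid
Product: 5 (E)-4-acetoxycinnamic acid
Conditions: Ac2O (2.0 equiv), 4-(dimethylamino)pyridine (DMAP, cat.), pyridine, 0 °C → rt, 3 h; then H2O (30 min), aq HCl, filter
Reagents that add atoms: acetic anhydride, CC(=O)OC(C)=O
Why: DMAP-catalysed O-acetylation (nucleophilic acyl substitution) masks the phenol against self-acylation in the later steps, and the aqueous quench hydrolyses any mixed anhydride back to the free acid.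

Step 3
Reactants: 5 (E)-4-acetoxycinnamic acid
Product: 6 (E)-4-acetoxycinnamoyl chloride
Conditions: (COCl)2 (1.5 equiv), N,N-dimethylformamide (DMF, cat.), CH2Cl2, 0 °C → rt, 2 h; evaporate (toluene chase), use crude solid
Reagents that add atoms: oxalyl chloride, O=C(Cl)C(=O)Cl
Why: DMF-catalysed (Vilsmeier-type) acid chloride formation runs under non-basic conditions with only gaseous by-products and touches neither the aryl acetate nor the E-alkene.

Step 4
Reactants: 7 spermidine
Product: 9 N4-Boc-N1,N8-bis(trifluoroacetyl)spermidine, via N1,N8-bis(trifluoroacetyl)spermidine 8 (not isolated)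
Conditions: CF3CO2Et (2.1 equiv), MeOH, −78 → 0 °C, 1 h; then Boc2O (1.3 equiv), 0 °C → rt, 16 h; chromatography
Reagents that add atoms: ethyl trifluoroacetate, CCOC(=O)C(F)(F)F; di-tert-butyl dicarbonate, CC(C)(C)OC(=O)OC(=O)OC(C)(C)C
Why: Kinetically selective ester aminolysis puts trifluoroacetyl only on the two unhindered primary amines at low temperature, after which carbamate formation with Boc2O can occur only at the one remaining basic nitrogen (N4).

Step 5
Reactants: 9 N4-Boc-N1,N8-bis(trifluoroacetyl)spermidine
Product: 10 N4-Boc-spermidine, tert-butyl N-(4-aminobutyl)-N-(3-aminopropyl)carbamate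
Conditions: 7 M NH3 in MeOH, sealed, rt → 40 °C, 24 h; evaporate, basic extraction into CH2Cl2
Reagents that add atoms: none
Why: Ammonolysis (acyl transfer) cleaves the strongly electrophilic trifluoroacetamides while the Boc carbamate is inert to ammonia.

Step 6
Reactants: 10 N4-Boc-spermidine; 6 (E)-4-acetoxycinnamoyl chloride
Product: 11 N4-Boc-N1,N8-bis[(E)-4-acetoxycinnamoyl]spermidine
Conditions: 6 (2.2 equiv), Et3N (2.5 equiv), CH2Cl2, −10 → 0 °C, 10 added dropwise to 6, 1 h; aq citric acid then aq NaHCO3 wash; chromatography
Reagents that add atoms: none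
Why: Schotten–Baumann-type N-acylation gives the two amides because the acid chloride is far more electrophilic than the aryl acetate at low temperature and N4 is blocked as its carbamate.

Step 7
Reactants: 11 N4-Boc-N1,N8-bis[(E)-4-acetoxycinnamoyl]spermidine
Product: 12 N4-Boc-N1,N8-bis[(E)-4-hydroxycinnamoyl]spermidine
Conditions: 7 M NH3 in MeOH, THF, 0 °C → rt, 2 h; evaporate, H2O wash, chromatography
Reagents that add atoms: none
Why: Chemoselective ammonolysis of the activated phenyl esters frees both phenols without touching the amides, the carbamate or the E-alkenes.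

Step 8
Reactants: 12 N4-Boc-N1,N8-bis[(E)-4-hydroxycinnamoyl]spermidine
Product: 13 N1,N8-bis[(E)-4-hydroxycinnamoyl]spermidine hydrochloride
Conditions: 4 M HCl in 1,4-dioxane (10 equiv), 0 °C → rt, 2 h, dark; dilute with Et2O, filter the salt
Reagents that add atoms: hydrogen chloride, Cl
Why: Acidolytic Boc cleavage (loss of the tert-butyl cation as isobutene, then decarboxylation of the carbamic acid) frees N4 as its ammonium chloride, which precipitates, while amides and cinnamoyl alkenes are stable to anhydrous HCl at room temperature.

Step 9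
Reactants: 13 N1,N8-bis[(E)-4-hydroxycinnamoyl]spermidine hydrochloride
Product: 14 N1,N8-bis[(E)-p-coumaroyl]spermidine (target)
Conditions: 1.0 M aq NaOH (1.0 equiv), MeOH/H2O, 0 °C, to pH about 9.5–10; desalt on C18 silica (H2O, then MeOH) or extract with n-BuOH; dark
Reagents that add atoms: none
Why: A simple acid–base neutralisation with exactly one equivalent of NaOH liberates the secondary amine without ionising the phenols to a significant extent and changes no covalent bond.

## Compound list

1 | 4-hydroxybenzaldehyde | O=Cc1ccc(O)cc1 | starting material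
2 | malonic acid | OC(=O)CC(=O)O | starting material
3 | 2-(4-hydroxybenzylidene)malonic acid | OC(=O)C(=Cc1ccc(O)cc1)C(=O)O | intermediate
4 | (E)-4-hydroxycinnamic acid (p-coumaric acid) | OC(=O)/C=C/c1ccc(O)cc1 | intermediate
5 | (E)-4-acetoxycinnamic acid | CC(=O)Oc1ccc(/C=C/C(=O)O)cc1 | intermediate
6 | (E)-4-acetoxycinnamoyl chloride | CC(=O)Oc1ccc(/C=C/C(=O)Cl)cc1 | intermediate
7 | spermidine, N-(3-aminopropyl)butane-1,4-diamine | NCCCCNCCCN | starting material
8 | N1,N8-bis(trifluoroacetyl)spermidine | O=C(NCCCCNCCCNC(=O)C(F)(F)F)C(F)(F)F | intermediate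
9 | N4-Boc-N1,N8-bis(trifluoroacetyl)spermidine, tert-butyl N-[4-(2,2,2-trifluoroacetamido)butyl]-N-[3-(2,2,2-trifluoroacetamido)propyl]carbamate | CC(C)(C)OC(=O)N(CCCCNC(=O)C(F)(F)F)CCCNC(=O)C(F)(F)F | intermediate
10 | N4-Boc-spermidine, tert-butyl N-(4-aminobutyl)-N-(3-aminopropyl)carbamate | CC(C)(C)OC(=O)N(CCCCN)CCCN | intermediate
11 | N4-Boc-N1,N8-bis[(E)-4-acetoxycinnamoyl]spermidine | CC(=O)Oc1ccc(/C=C/C(=O)NCCCCN(CCCNC(=O)/C=C/c2ccc(OC(C)=O)cc2)C(=O)OC(C)(C)C)cc1 | intermediate
12 | N4-Boc-N1,N8-bis[(E)-4-hydroxycinnamoyl]spermidine | O=C(/C=C/c1ccc(O)cc1)NCCCCN(CCCNC(=O)/C=C/c1ccc(O)cc1)C(=O)OC(C)(C)C | intermediate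
13 | N1,N8-bis[(E)-4-hydroxycinnamoyl]spermidine hydrochloride | O=C(/C=C/c1ccc(O)cc1)NCCCC[NH2+]CCCNC(=O)/C=C/c1ccc(O)cc1.[Cl-] | intermediate
14 | N1,N8-bis[(E)-p-coumaroyl]spermidine | O=C(/C=C/c1ccc(O)cc1)NCCCCNCCCNC(=O)/C=C/c1ccc(O)cc1 | target

## Step count and risks

Total step count: 9.
Longest linear sequence: 7 steps (steps 1, 2, 3, 6, 7, 8, 9 from 4-hydroxybenzaldehyde). The spermidine branch (steps 4 and 5) joins at step 6.

Three steps most likely to fail, with fallbacks:

Step 4 (one-pot selective protection). The risk is incomplete discrimination between primary and secondary nitrogen, giving mixtures of trifluoroacetyl/Boc regioisomers. The fallback sets out from 7 and comes back at 10. Spermidine is treated with N-(ethoxycarbonyl)phthalimide (2.0 equiv, CHCl3, rt), which can form an imide only at a primary amine and so gives N1,N8-diphthaloylspermidine F1. Boc2O/Et3N in CH2Cl2 then gives N4-Boc-N1,N8-diphthaloylspermidine F2. Hydrazinolysis (N2H4·H2O, EtOH, reflux; filter off phthalhydrazide) releases 10.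

Step 6 (bis-acylation). The risks are aminolysis of the aryl acetates by the primary amines (N-acetyl by-products) and partial hydrolysis of 6 leading to mono-amide. The fallback sets out from 4 (with 10 as partner) and comes back at 12, dropping the phenol protection and the acid chloride. Acid 4 (2.2 equiv) is activated with EDC·HCl/HOBt in DMF at 0 °C to give in situ 1H-benzotriazol-1-yl (E)-4-hydroxycinnamate F3, which acylates 10 at rt to give 12 directly. A short NH3/MeOH treatment cleaves any phenolic ester oligomers. Steps 2, 3 and 7 are then unnecessary.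

Step 8 (acidic Boc removal). The risks are ring tert-butylation of the electron-rich phenols, acid-promoted E/Z erosion, and awkward handling of the salt and free base. The fallback sets out from 4 (with 7 as the amine partner) and comes back at 14, avoiding N4 protection and acid altogether. Acid 4 with N-hydroxysuccinimide and dicyclohexylcarbodiimide (THF, 0 °C → rt; filter the urea) gives crystalline N-succinimidyl (E)-4-hydroxycinnamate F4. Of this, 2.0 equiv are added to spermidine 7 in DMF/CH2Cl2 at −20 → 0 °C. The primary amines react much faster than the hindered secondary amine, so 14 is obtained directly after adjustment to pH about 9.5 and C18 purification.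

## Further compounds

F1 | step 4 | N1,N8-diphthaloylspermidine | O=C1c2ccccc2C(=O)N1CCCCNCCCN1C(=O)c2ccccc2C1=O
F2 | step 4 | N4-Boc-N1,N8-diphthaloylspermidine | CC(C)(C)OC(=O)N(CCCCN1C(=O)c2ccccc2C1=O)CCCN1C(=O)c2ccccc2C1=O
F3 | step 6 | 1H-benzotriazol-1-yl (E)-4-hydroxycinnamate | O=C(/C=C/c1ccc(O)cc1)On1nnc2ccccc12
F4 | step 8 | N-succinimidyl (E)-4-hydroxycinnamate | O=C(/C=C/c1ccc(O)cc1)ON1C(=O)CCC1=O
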